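## Analysis of the target

The target is a flavanone, a 2-aryl-2,3-dihydro-4H-chromen-4-one. Ring A is a phloroglucinol unit (O1, 5-OH, 7-OH) with a 3-methylbut-2-enyl (prenyl) group at C8. Ring C is the dihydropyranone. Ring B is a 2',4'-dihydroxyphenyl group with a 2-methylbut-3-en-2-yl (1,1-dimethylallyl) group at C5'.

There is one stereocentre, C2. With the priorities O1 > C1' > C3 > H the descriptor in the SMILES string is (S). C2 is benzylic, bound to O1 and β to the C4 carbonyl, so it can be lost in two ways. Base opens ring C by a retro-oxa-Michael reaction. Acid ionises the C2–O1 bond, helped by the ortho and para oxygens of ring B.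

The sensitive groups are four free phenols, a trisubstituted olefin ortho to 7-OH and a terminal vinyl group ortho to 4'-OH. Acid adds each phenol to its neighbouring olefin. The two olefins rule out hydrogenation and hydrogenolysis.

The difficulties are placing the prenyl group at C8 and not at C6, installing the reversed prenyl group at C5', and keeping C2 intact through ring construction and deprotection.

The route rests on one feature. Once C8 carries the prenyl group, C4a is the only unsubstituted carbon ortho to O1. It is also ortho to O5 and para to O7. An acyl carbon tethered through O1–C2–C3 can therefore attack only there, and the C4–C4a bond can be made last.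

## Retrosynthetic reasoning

**Protecting groups.** Target 22 is traced back to the diacetate 21 and then to the fully protected flavanone 20. Ring B carries acetates because O-acyl groups lower its donor strength and so hold the benzylic C2–O1 bond against heterolysis. Ring A carries silyl ethers because they keep it nucleophilic. Both are removed without acid and without strong base: the silyl ethers by buffered fluoride, the acetates by neutral methanolysis.

**C4–C4a.** Flavanone 20 is cut at the aryl ketone bond to give the 3-aryl-3-aryloxypropanoic acid 18, which reacts through its mixed anhydride 19. The cut is placed here because the closure is intramolecular, can reach only C4a, and delivers C4 directly as the ketone. Closing O1–C2 instead would need a chalcone and base, with no control at C2. The forward reaction has to acylate C4a without ionising C2–O1 and without touching either olefin.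

**Carboxyl unmasking.** Acid 18 comes from the tert-butyl ester 16 through the silyl ester 17. A tert-butyl ester is chosen because it is cleaved at the alkyl–oxygen bond under non-basic conditions. Saponification would strip the aryl acetates and could expel the β-aryloxy group.

**O1–C2.** Ester 16 is cut at the aryl ether bond to give the (R)-carbinol 11 and the phenol 15. The forward reaction is a Mitsunobu substitution with inversion, so the carbinol has to be (R). This joins the two halves late and uses the one free hydroxyl of 15.

**C2–C3.** Carbinol 11 is cut between C2 and C3 to give the aldehyde 6 and the silyl ketene acetal 9, which is made from the ester 7 through its enolate 8. The forward reaction is an enantioselective acetate aldol addition. It is run under Lewis-acid conditions so that the adduct is held as the silyl ether 10 until work-up. A metal alkoxide next to the ortho acetate could take up the acetyl group.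

**Ring B.** Aldehyde 6 arises by acetylation of the phenol 5, which is the product of an aromatic Claisen rearrangement of the prenyl ether 4. The [3,3] shift turns an O-prenyl group into a C-(1,1-dimethylallyl) group, which makes the quaternary carbon at C5'. Ether 4 comes from the hydroxy aldehyde 3 by acetylation, and 3 from aldehyde 1 and bromide 2. The acetate on O2 removes the hydrogen bond to the formyl group that would otherwise steer the shift to C3.

**Ring A.** Phenol 15 is cut at the C8–prenyl bond to give the bis-silyl ether 13, its sodium salt 14 and bromide 2. Ether 13 comes from the triol 12. The three hydroxyls of 12 are equivalent, and in 13 the two positions ortho to the free hydroxyl are equivalent. Ortho C-prenylation therefore gives one product, with the free hydroxyl next to the prenyl group as the Mitsunobu step needs.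

## Alternatives that were turned down

**Alternative 1: ring C by aryl ether closure at C8a.**
- Disconnection: O1–C8a.
- Key step: the 1,3-diol aryl triflate A2 would cyclise with a zerovalent palladium catalyst carrying a bulky di-tert-butyl biaryl phosphine and a carbonate base to the flavan-4-ol A1.
- For it: the carbinol oxygen is arylated, so no substitution takes place at C2 and the configuration is retained by construction. The conditions are not acidic. The 1,3-diol can be set by aldol and directed reduction.
- Against it: the triflate of A2 has the prenyl group on one side and a branched carbinol chain on the other, on a ring with two alkoxy donors. Oxidative addition and C–O reductive elimination are both slow in that setting. A secondary benzylic alkoxide on palladium can undergo β-hydride elimination, and the carbonate can cleave the S–O bond of the triflate. After the closure the C4 carbinol of A1 has to be oxidised, so a second stereocentre is controlled only to be destroyed. Four methoxymethyl ethers then have to come off with acid, which is the condition that adds 7-OH and 4'-OH to their neighbouring olefins. The ring A half of A2 is a hexasubstituted benzene and takes many steps.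
- Comparison: this alternative is stronger on the safety of C2 during ring closure. The chosen route offers C4 at the ketone level straight from the closure, a ring A piece made in two steps, and a non-acidic end game.

**Alternative 2: ring C by cycloaddition of a quinone methide with a hydroxystyrene.**
- Disconnection: C3–C4 and O1–C2 together.
- Key step: the salicylaldehyde A4 would be condensed with an orthoformate under a chiral phosphoric acid to a cationic heterodiene, which adds the 2-hydroxystyrene A5 in a [4+2] sense to the 4-methoxyflavan A3.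
- For it: it is the most convergent plan. Two bonds, ring C and C2 are made in one catalytic enantioselective step from two small components.
- Against it: A3 has C4 as a methyl ether. It must be oxidised to the ketone late, in the presence of a prenyl group with allylic C–H bonds, electron-rich arenes and a free phenol. The C4 stereocentre is wasted. The acid catalyst meets a free hydroxyl ortho to the prenyl group in A4, aryl silyl ethers, and in A5 an electron-rich hydroxystyrene that dimerises under acid. The silyloxy group next to the formyl carbon of A4 crowds the reacting centre. Facial control on so hindered a heterodiene is untested.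
- Comparison: this alternative is stronger in step count to the tricycle and in setting C2 by catalysis at ring formation. The chosen route offers the right oxidation level at C4 and no oxidation after ring closure.

**Alternative 3: ring A by photochemical Wolff rearrangement and benzannulation.**
- Disconnection: C5–C6, C7–C8 and C4a–C5, so that ring A is built onto a dihydropyranone.
- Key step: irradiation of the diazo ketone A7 would trigger a Wolff shift, [2+2] addition of the resulting ketene to the siloxyalkyne A8, and an electrocyclic opening and reclosure that ends in the flavanone A6.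
- For it: the regiochemistry of ring A is fixed by the precursors. The prenyl group sits at C8 because it is on the diazo carbon of A7, O7 is silylated because it comes from A8, and O5 is free. The conditions are neutral and C2 is never next to a leaving group.
- Against it: A7 is a 6-acyl-2-aryl-dihydropyranone with a diazo group beside a prenyl methylene, and it is long to make. A 1,2-hydride shift from that methylene competes with the Wolff shift. The pericyclic cascade needs heating, which a 2-aryl-dihydropyranone may not survive. A8 is sensitive to moisture.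
- Comparison: this alternative is stronger in regiocontrol on ring A and in differentiating O5 from O7. The chosen route gets the same regiochemical result from the symmetry of 12 and from the tether, in far fewer steps.

Key step: step 10

Assumption: in step 5 the sense of induction is specified by the face of the aldehyde that has to be attacked (Re, giving the (R)-carbinol). The catalyst antipode that does this is the one to be used, and the configuration of 11 is to be confirmed by Mosher ester analysis before the material is carried on.

## Route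

**Step 1**
Reactants: 1 2,4-dihydroxybenzaldehyde; 2 1-bromo-3-methylbut-2-ene (prenyl bromide)
Product: 3 2-hydroxy-4-[(3-methylbut-2-en-1-yl)oxy]benzaldehyde
Conditions: K2CO3 (1.0 equiv), acetone, rt
Reagents that add atoms: none
Why: Williamson etherification; the 4-OH is para to the formyl group, more acidic and free, while the 2-OH is tied up in a hydrogen bond to the carbonyl, so monoalkylation at O4 should dominate.

**Step 2**
Reactants: 3 2-hydroxy-4-[(3-methylbut-2-en-1-yl)oxy]benzaldehyde
Product: 4 2-formyl-5-[(3-methylbut-2-en-1-yl)oxy]phenyl acetate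
Conditions: Ac2O, Et3N, DMAP (cat.), CH2Cl2, 0 °C → rt
Reagents that add atoms: acetic anhydride, CC(=O)OC(C)=O
Why: DMAP-catalysed acetylation of the chelated phenol; the acetate removes the hydrogen bond that would direct the coming rearrangement to C3.

**Step 3**
Reactants: 4 2-formyl-5-[(3-methylbut-2-en-1-yl)oxy]phenyl acetate
Product: 6 4-formyl-6-(2-methylbut-3-en-2-yl)-1,3-phenylene diacetate, via 2-formyl-5-hydroxy-4-(2-methylbut-3-en-2-yl)phenyl acetate 5 (not isolated)
Conditions: PhNEt2, 185 °C, Ar; then rt, Ac2O, Et3N, DMAP (cat.)
Reagents that add atoms: acetic anhydride, CC(=O)OC(C)=O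
Why: Aromatic Claisen rearrangement with allyl inversion turns the O-prenyl group into a C-(1,1-dimethylallyl) group; C5 is open whereas C3 lies between two oxygen substituents and would have to take a quaternary carbon, so migration to C5 is expected. Acetylation in the same flask caps the new phenol before it can add to the olefin or rearrange further, and any acetyl scrambling during heating converges on the diacetate.

**Step 4**
Reactants: 7 tert-butyl acetate
Product: 9 tert-butyl[(1-tert-butoxyethenyl)oxy]dimethylsilane, via lithium enolate of tert-butyl acetate 8 (not isolated)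
Conditions: LiN(iPr)2, THF, −78 °C; t-BuMe2SiCl, DMPU, −78 °C → rt; distillation
Reagents that add atoms: tert-butyl(chloro)dimethylsilane, CC(C)(C)[Si](C)(C)Cl
Why: Kinetic enolisation of a tert-butyl ester, which does not self-condense at −78 °C, followed by O-silylation in the presence of a polar additive gives the silyl ketene acetal.

**Step 5**
Reactants: 6 4-formyl-6-(2-methylbut-3-en-2-yl)-1,3-phenylene diacetate; 9 tert-butyl[(1-tert-butoxyethenyl)oxy]dimethylsilane
Product: 11 tert-butyl (3R)-3-[2,4-diacetoxy-5-(2-methylbut-3-en-2-yl)phenyl]-3-hydroxypropanoate, via trichlorosilyl ether of the aldol 10 (not isolated)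
Conditions: SiCl4 (1.1 equiv), chiral bisphosphoramide (two N,N'-dimethyl-1,1'-binaphthyl-2,2'-diamine phosphoramide units joined by an N,N'-dimethylpentane-1,5-diamine chain; 5 mol%, antipode for Re-face attack), CH2Cl2, −78 °C; cold aq. NaHCO3
Reagents that add atoms: none
Why: Lewis-base-catalysed Mukaiyama aldol addition; the phosphoramide-bound trichlorosilyl cation activates the aldehyde in a chiral pocket and the ketene acetal adds to the Re face, which sets C2 of the later flavanone as the (R)-carbinol. The adduct stays a trichlorosilyl ether until the cold quench, so no metal alkoxide sits next to the ortho acetate, and the aryl acetates and the vinyl group are inert to SiCl4 at −78 °C.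

**Step 6**
Reactants: 12 benzene-1,3,5-triol (phloroglucinol)
Product: 13 3,5-bis[(tert-butyldimethylsilyl)oxy]phenol
Conditions: t-BuMe2SiCl (2.0 equiv), imidazole, DMF, 0 °C → rt; chromatography
Reagents that add atoms: tert-butyl(chloro)dimethylsilane, CC(C)(C)[Si](C)(C)Cl
Why: Statistical silylation of three equivalent hydroxyls; only one bis-silyl ether is possible, and it should separate readily from the mono- and tris-silylated material.

**Step 7**
Reactants: 13 3,5-bis[(tert-butyldimethylsilyl)oxy]phenol; 2 1-bromo-3-methylbut-2-ene
Product: 15 3,5-bis[(tert-butyldimethylsilyl)oxy]-2-(3-methylbut-2-en-1-yl)phenol, via sodium 3,5-bis[(tert-butyldimethylsilyl)oxy]phenoxide 14 (not isolated)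
Conditions: NaH (1.0 equiv), toluene, 0 °C; then 2 (1.0 equiv), rt
Reagents that add atoms: none
Why: C-allylation of a sodium aryloxide in a non-coordinating solvent, where the contact ion pair delivers the allylic bromide to the ortho carbon; the two ortho positions are equivalent and the para position lies between two bulky silyloxy groups, so one C-prenyl phenol is expected, with its free hydroxyl next to the prenyl group.

**Step 8**
Reactants: 11 tert-butyl (3R)-3-[2,4-diacetoxy-5-(2-methylbut-3-en-2-yl)phenyl]-3-hydroxypropanoate; 15 3,5-bis[(tert-butyldimethylsilyl)oxy]-2-(3-methylbut-2-en-1-yl)phenol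
Product: 16 tert-butyl (3S)-3-{3,5-bis[(tert-butyldimethylsilyl)oxy]-2-(3-methylbut-2-en-1-yl)phenoxy}-3-[2,4-diacetoxy-5-(2-methylbut-3-en-2-yl)phenyl]propanoate
Conditions: PPh3, DIAD, toluene, 0 °C → rt
Reagents that add atoms: none
Why: Mitsunobu etherification; the aryloxide displaces the alkoxyphosphonium group by SN2 with inversion, so the (R)-carbinol gives the (S)-ether. The two acetoxy groups on ring B disfavour ionisation of the benzylic centre, and the bulky tert-butyl ester slows elimination to the cinnamate.

**Step 9**
Reactants: 16 tert-butyl (3S)-3-{3,5-bis[(tert-butyldimethylsilyl)oxy]-2-(3-methylbut-2-en-1-yl)phenoxy}-3-[2,4-diacetoxy-5-(2-methylbut-3-en-2-yl)phenyl]propanoate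
Product: 18 (3S)-3-{3,5-bis[(tert-butyldimethylsilyl)oxy]-2-(3-methylbut-2-en-1-yl)phenoxy}-3-[2,4-diacetoxy-5-(2-methylbut-3-en-2-yl)phenyl]propanoic acid, via trimethylsilyl ester of the acid 17 (not isolated)
Conditions: Me3SiOTf, 2,6-lutidine, CH2Cl2, 0 °C; aq. citric acid
Reagents that add atoms: none
Why: Silyl-triflate cleavage of a tert-butyl ester; silylation of the carbonyl oxygen and loss of 2-methylpropene give the silyl ester, which hydrolyses on work-up. The medium is buffered and free of hydroxide, so the aryl acetates, aryl silyl ethers, olefins and the β-aryloxy group are left alone.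

**Step 10**
Reactants: 18 (3S)-3-{3,5-bis[(tert-butyldimethylsilyl)oxy]-2-(3-methylbut-2-en-1-yl)phenoxy}-3-[2,4-diacetoxy-5-(2-methylbut-3-en-2-yl)phenyl]propanoic acid
Product: 20 (2S)-5,7-bis[(tert-butyldimethylsilyl)oxy]-2-[2,4-diacetoxy-5-(2-methylbut-3-en-2-yl)phenyl]-8-(3-methylbut-2-en-1-yl)-2,3-dihydro-4H-chromen-4-one, via mixed trifluoroacetic anhydride of the acid 19 (not isolated)
Conditions: (CF3CO)2O (1.3 equiv), CH2Cl2, −20 → 0 °C; aq. NaHCO3
Reagents that add atoms: none
Why: Trifluoroacetic anhydride turns the acid into the mixed anhydride 19; its acyl carbon is attacked by C4a of ring A, and loss of a proton from the arenium ion gives the aryl ketone. This is an intramolecular Friedel–Crafts acylation, and the closest known case is the cyclisation of 3-aryloxypropanoic acids to chroman-4-ones under the same activation. Ring C closes in a 6-exo-trig mode at the acyl carbon, the new C4–C4a bond completing the six-membered ring through O1, C2 and C3. No stereocentre is formed; C2 is carried through from step 8. The step needs regioselectivity, and the substrate supplies it: the tether reaches only the two carbons ortho to O1, C8 is occupied by the prenyl group, and C4a is activated by O1 and O5 (ortho) and O7 (para). That donor strength should allow the closure without a metal Lewis acid and below room temperature, which spares the prenyl group, the vinyl group and the silyl ethers. The step also needs retention at C2, which the electron-poor acetoxy groups on ring B and the low temperature secure by disfavouring heterolysis of C2–O1. The anhydride is kept near one equivalent so that intermolecular trifluoroacetylation of ring A cannot compete once the acid is consumed.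

**Step 11**
Reactants: 20 (2S)-5,7-bis[(tert-butyldimethylsilyl)oxy]-2-[2,4-diacetoxy-5-(2-methylbut-3-en-2-yl)phenyl]-8-(3-methylbut-2-en-1-yl)-2,3-dihydro-4H-chromen-4-one
Product: 21 4-[(2S)-5,7-dihydroxy-8-(3-methylbut-2-en-1-yl)-4-oxo-3,4-dihydro-2H-chromen-2-yl]-6-(2-methylbut-3-en-2-yl)-1,3-phenylene diacetate
Conditions: Bu4NF, AcOH (1:1), THF, 0 °C
Reagents that add atoms: none
Why: Fluoride cleavage of aryl silyl ethers; the acetic acid buffer keeps the liberated phenoxides protonated, so ring C should not open by retro-oxa-Michael reaction and C2 should keep its configuration.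

**Step 12**
Reactants: 21 4-[(2S)-5,7-dihydroxy-8-(3-methylbut-2-en-1-yl)-4-oxo-3,4-dihydro-2H-chromen-2-yl]-6-(2-methylbut-3-en-2-yl)-1,3-phenylene diacetate
Product: 22 (2S)-2-[2,4-dihydroxy-5-(2-methylbut-3-en-2-yl)phenyl]-5,7-dihydroxy-8-(3-methylbut-2-en-1-yl)-2,3-dihydro-4H-chromen-4-one (AChE-IN-17)
Conditions: NH4OAc, MeOH/H2O (4:1), rt
Reagents that add atoms: none
Why: Neutral ammonium-acetate-mediated methanolysis of aryl acetates; aryl esters are activated esters and should cleave without base strong enough to open the flavanone and without acid that would add a phenol to either olefin.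

## Compound list

1 | 2,4-dihydroxybenzaldehyde | O=Cc1ccc(O)cc1O | starting material
2 | 1-bromo-3-methylbut-2-ene (prenyl bromide) | CC(C)=CCBr | starting material
3 | 2-hydroxy-4-[(3-methylbut-2-en-1-yl)oxy]benzaldehyde | O=Cc1ccc(OCC=C(C)C)cc1O | intermediate
4 | 2-formyl-5-[(3-methylbut-2-en-1-yl)oxy]phenyl acetate | O=Cc1ccc(OCC=C(C)C)cc1OC(C)=O | intermediate
5 | 2-formyl-5-hydroxy-4-(2-methylbut-3-en-2-yl)phenyl acetate | O=Cc1cc(C(C)(C)C=C)c(O)cc1OC(C)=O | intermediate
6 | 4-formyl-6-(2-methylbut-3-en-2-yl)-1,3-phenylene diacetate | O=Cc1cc(C(C)(C)C=C)c(OC(C)=O)cc1OC(C)=O | intermediate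
7 | tert-butyl acetate | CC(=O)OC(C)(C)C | starting material
8 | lithium 1-tert-butoxyethenolate (lithium enolate of tert-butyl acetate) | [Li]OC(=C)OC(C)(C)C | intermediate
9 | tert-butyl[(1-tert-butoxyethenyl)oxy]dimethylsilane | C=C(OC(C)(C)C)O[Si](C)(C)C(C)(C)C | intermediate
10 | tert-butyl (3R)-3-[2,4-diacetoxy-5-(2-methylbut-3-en-2-yl)phenyl]-3-[(trichlorosilyl)oxy]propanoate | CC(C)(C)OC(=O)C[C@@H](O[Si](Cl)(Cl)Cl)c1cc(C(C)(C)C=C)c(OC(C)=O)cc1OC(C)=O | intermediate
11 | tert-butyl (3R)-3-[2,4-diacetoxy-5-(2-methylbut-3-en-2-yl)phenyl]-3-hydroxypropanoate | CC(C)(C)OC(=O)C[C@@H](O)c1cc(C(C)(C)C=C)c(OC(C)=O)cc1OC(C)=O | intermediate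
12 | benzene-1,3,5-triol (phloroglucinol) | Oc1cc(O)cc(O)c1 | starting material
13 | 3,5-bis[(tert-butyldimethylsilyl)oxy]phenol | Oc1cc(O[Si](C)(C)C(C)(C)C)cc(O[Si](C)(C)C(C)(C)C)c1 | intermediate
14 | sodium 3,5-bis[(tert-butyldimethylsilyl)oxy]phenoxide | [Na+].[O-]c1cc(O[Si](C)(C)C(C)(C)C)cc(O[Si](C)(C)C(C)(C)C)c1 | intermediate
15 | 3,5-bis[(tert-butyldimethylsilyl)oxy]-2-(3-methylbut-2-en-1-yl)phenol | Oc1cc(O[Si](C)(C)C(C)(C)C)cc(O[Si](C)(C)C(C)(C)C)c1CC=C(C)C | intermediate
16 | tert-butyl (3S)-3-{3,5-bis[(tert-butyldimethylsilyl)oxy]-2-(3-methylbut-2-en-1-yl)phenoxy}-3-[2,4-diacetoxy-5-(2-methylbut-3-en-2-yl)phenyl]propanoate | CC(C)(C)OC(=O)C[C@H](Oc1cc(O[Si](C)(C)C(C)(C)C)cc(O[Si](C)(C)C(C)(C)C)c1CC=C(C)C)c1cc(C(C)(C)C=C)c(OC(C)=O)cc1OC(C)=O | intermediate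
17 | trimethylsilyl (3S)-3-{3,5-bis[(tert-butyldimethylsilyl)oxy]-2-(3-methylbut-2-en-1-yl)phenoxy}-3-[2,4-diacetoxy-5-(2-methylbut-3-en-2-yl)phenyl]propanoate | C[Si](C)(C)OC(=O)C[C@H](Oc1cc(O[Si](C)(C)C(C)(C)C)cc(O[Si](C)(C)C(C)(C)C)c1CC=C(C)C)c1cc(C(C)(C)C=C)c(OC(C)=O)cc1OC(C)=O | intermediate
18 | (3S)-3-{3,5-bis[(tert-butyldimethylsilyl)oxy]-2-(3-methylbut-2-en-1-yl)phenoxy}-3-[2,4-diacetoxy-5-(2-methylbut-3-en-2-yl)phenyl]propanoic acid | OC(=O)C[C@H](Oc1cc(O[Si](C)(C)C(C)(C)C)cc(O[Si](C)(C)C(C)(C)C)c1CC=C(C)C)c1cc(C(C)(C)C=C)c(OC(C)=O)cc1OC(C)=O | intermediate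
19 | (3S)-3-{3,5-bis[(tert-butyldimethylsilyl)oxy]-2-(3-methylbut-2-en-1-yl)phenoxy}-3-[2,4-diacetoxy-5-(2-methylbut-3-en-2-yl)phenyl]propanoic trifluoroacetic anhydride | O=C(C[C@H](Oc1cc(O[Si](C)(C)C(C)(C)C)cc(O[Si](C)(C)C(C)(C)C)c1CC=C(C)C)c1cc(C(C)(C)C=C)c(OC(C)=O)cc1OC(C)=O)OC(=O)C(F)(F)F | intermediate
20 | (2S)-5,7-bis[(tert-butyldimethylsilyl)oxy]-2-[2,4-diacetoxy-5-(2-methylbut-3-en-2-yl)phenyl]-8-(3-methylbut-2-en-1-yl)-2,3-dihydro-4H-chromen-4-one | C=CC(C)(C)c1cc([C@@H]2CC(=O)c3c(O[Si](C)(C)C(C)(C)C)cc(O[Si](C)(C)C(C)(C)C)c(CC=C(C)C)c3O2)c(OC(C)=O)cc1OC(C)=O | intermediate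
21 | 4-[(2S)-5,7-dihydroxy-8-(3-methylbut-2-en-1-yl)-4-oxo-3,4-dihydro-2H-chromen-2-yl]-6-(2-methylbut-3-en-2-yl)-1,3-phenylene diacetate | C=CC(C)(C)c1cc([C@@H]2CC(=O)c3c(O)cc(O)c(CC=C(C)C)c3O2)c(OC(C)=O)cc1OC(C)=O | intermediate
22 | (2S)-2-[2,4-dihydroxy-5-(2-methylbut-3-en-2-yl)phenyl]-5,7-dihydroxy-8-(3-methylbut-2-en-1-yl)-2,3-dihydro-4H-chromen-4-one (AChE-IN-17) | C=CC(C)(C)c1cc([C@@H]2CC(=O)c3c(O)cc(O)c(CC=C(C)C)c3O2)c(O)cc1O | target

## Step count and least certain steps

Total: 12 steps. Longest linear sequence: 9 steps (1, 2, 3, 5, 8, 9, 10, 11, 12, from compound 1). The ring A branch (steps 6 and 7) and the ketene acetal (step 4) join at steps 8 and 5.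

**Step 10 (key step).**
- What may go wrong: intermolecular trifluoroacetylation of the electron-rich ring A; protonation of the prenyl olefin by the trifluoroacetic acid set free; heterolysis of the C2–O1 bond with loss of configuration or elimination towards the cinnamic acid; ipso attack at C8 with loss of the prenyl cation. Loss of the silyl group on O5 after ring closure would be harmless, because step 11 removes it anyway.
- Fallback: from 18, the carboxyl group is converted under neutral conditions with 1-chloro-N,N,2-trimethylprop-1-en-1-amine (CH2Cl2, 0 °C) into (3S)-3-{3,5-bis[(tert-butyldimethylsilyl)oxy]-2-(3-methylbut-2-en-1-yl)phenoxy}-3-[2,4-diacetoxy-5-(2-methylbut-3-en-2-yl)phenyl]propanoyl chloride F1. This is ionised with AgOTf in the presence of 2,6-di-tert-butyl-4-methylpyridine at −78 °C. The acyl triflate acylates C4a in an aprotic, proton-scavenged medium and the sequence returns to 20.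

**Step 8.**
- What may go wrong: elimination of water across C2–C3 to the cinnamate; partial loss of configuration if the alkoxyphosphonium ion ionises, which the ortho acetoxy group can assist by participation; acetyl migration from O2' to the carbinol oxygen before activation; slow reaction of the ortho-substituted, weakly acidic phenol.
- Fallback: from 11, reaction with Ph2PCl, Et3N and DMAP (cat.) in THF at 0 °C gives tert-butyl (3R)-3-[2,4-diacetoxy-5-(2-methylbut-3-en-2-yl)phenyl]-3-[(diphenylphosphanyl)oxy]propanoate F2. This is combined with 15 and 2,6-dimethyl-1,4-benzoquinone in CH2Cl2 at rt (oxidation–reduction condensation of an alkyl diphenylphosphinite, inversion at carbon, no azodicarboxylate-derived base). The sequence returns to 16.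

**Step 7.**
- What may go wrong: O-alkylation in place of C-alkylation if the aryloxide is too well solvated; a second prenylation; silyl transfer between aryloxide oxygens.
- Fallback: from 13, O-alkylation with 3-chloro-3-methylbut-1-yne (K2CO3, KI, CuI cat., acetone) gives 1,3-bis[(tert-butyldimethylsilyl)oxy]-5-[(2-methylbut-3-yn-2-yl)oxy]benzene F3. Partial hydrogenation (H2, Pd on CaCO3 poisoned with Pb(OAc)2, quinoline, EtOAc) gives 1,3-bis[(tert-butyldimethylsilyl)oxy]-5-[(2-methylbut-3-en-2-yl)oxy]benzene F4. An aromatic Claisen rearrangement (toluene, 110 °C) then moves the allyl group with inversion to the ortho carbon and returns to 15.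

**Step 5.**
- What may go wrong: poor facial selectivity if the ortho acetoxy group binds silicon and perturbs the catalyst pocket; slow addition to the ortho-substituted aldehyde; acetyl migration to the new hydroxyl during work-up.
- Fallback: from 6, Roskamp homologation with tert-butyl diazoacetate and SnCl2 (cat.) in CH2Cl2 gives tert-butyl 3-[2,4-diacetoxy-5-(2-methylbut-3-en-2-yl)phenyl]-3-oxopropanoate F5. Noyori asymmetric transfer hydrogenation with RuCl[(R,R)-TsDPEN](p-cymene) in HCO2H/Et3N reduces the aryl ketone to the (R)-carbinol and returns to 11.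

## Further compounds

F1 | step 10 | (3S)-3-{3,5-bis[(tert-butyldimethylsilyl)oxy]-2-(3-methylbut-2-en-1-yl)phenoxy}-3-[2,4-diacetoxy-5-(2-methylbut-3-en-2-yl)phenyl]propanoyl chloride | ClC(=O)C[C@H](Oc1cc(O[Si](C)(C)C(C)(C)C)cc(O[Si](C)(C)C(C)(C)C)c1CC=C(C)C)c1cc(C(C)(C)C=C)c(OC(C)=O)cc1OC(C)=O
F2 | step 8 | tert-butyl (3R)-3-[2,4-diacetoxy-5-(2-methylbut-3-en-2-yl)phenyl]-3-[(diphenylphosphanyl)oxy]propanoate | CC(C)(C)OC(=O)C[C@@H](OP(c1ccccc1)c1ccccc1)c1cc(C(C)(C)C=C)c(OC(C)=O)cc1OC(C)=O
F3 | step 7 | 1,3-bis[(tert-butyldimethylsilyl)oxy]-5-[(2-methylbut-3-yn-2-yl)oxy]benzene | C#CC(C)(C)Oc1cc(O[Si](C)(C)C(C)(C)C)cc(O[Si](C)(C)C(C)(C)C)c1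
F4 | step 7 | 1,3-bis[(tert-butyldimethylsilyl)oxy]-5-[(2-methylbut-3-en-2-yl)oxy]benzene | C=CC(C)(C)Oc1cc(O[Si](C)(C)C(C)(C)C)cc(O[Si](C)(C)C(C)(C)C)c1
F5 | step 5 | tert-butyl 3-[2,4-diacetoxy-5-(2-methylbut-3-en-2-yl)phenyl]-3-oxopropanoate | CC(C)(C)OC(=O)CC(=O)c1cc(C(C)(C)C=C)c(OC(C)=O)cc1OC(C)=O
A1 | alternative 1 | (2S,4S)-2-[2,4-bis(methoxymethoxy)-5-(2-methylbut-3-en-2-yl)phenyl]-5,7-bis(methoxymethoxy)-8-(3-methylbut-2-en-1-yl)-3,4-dihydro-2H-chromen-4-ol | C=CC(C)(C)c1cc([C@@H]2C[C@H](O)c3c(OCOC)cc(OCOC)c(CC=C(C)C)c3O2)c(OCOC)cc1OCOC
A2 | alternative 1 | 2-{(1S,3S)-3-[2,4-bis(methoxymethoxy)-5-(2-methylbut-3-en-2-yl)phenyl]-1,3-dihydroxypropyl}-3,5-bis(methoxymethoxy)-6-(3-methylbut-2-en-1-yl)phenyl trifluoromethanesulfonate | C=CC(C)(C)c1cc([C@@H](O)C[C@H](O)c2c(OCOC)cc(OCOC)c(CC=C(C)C)c2OS(=O)(=O)C(F)(F)F)c(OCOC)cc1OCOC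
A3 | alternative 2 | 5-[(tert-butyldimethylsilyl)oxy]-2-{(2S,4S)-5,7-bis[(tert-butyldimethylsilyl)oxy]-4-methoxy-8-(3-methylbut-2-en-1-yl)-3,4-dihydro-2H-chromen-2-yl}-4-(2-methylbut-3-en-2-yl)phenol | C=CC(C)(C)c1cc([C@@H]2C[C@H](OC)c3c(O[Si](C)(C)C(C)(C)C)cc(O[Si](C)(C)C(C)(C)C)c(CC=C(C)C)c3O2)c(O)cc1O[Si](C)(C)C(C)(C)C
A4 | alternative 2 | 4,6-bis[(tert-butyldimethylsilyl)oxy]-2-hydroxy-3-(3-methylbut-2-en-1-yl)benzaldehyde | O=Cc1c(O[Si](C)(C)C(C)(C)C)cc(O[Si](C)(C)C(C)(C)C)c(CC=C(C)C)c1O
A5 | alternative 2 | 5-[(tert-butyldimethylsilyl)oxy]-2-ethenyl-4-(2-methylbut-3-en-2-yl)phenol | C=Cc1cc(C(C)(C)C=C)c(O[Si](C)(C)C(C)(C)C)cc1O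
A6 | alternative 3 | (2S)-2-{2,4-bis[(tert-butyldimethylsilyl)oxy]-5-(2-methylbut-3-en-2-yl)phenyl}-5-hydroxy-8-(3-methylbut-2-en-1-yl)-7-[(triisopropylsilyl)oxy]-2,3-dihydro-4H-chromen-4-one | C=CC(C)(C)c1cc([C@@H]2CC(=O)c3c(O)cc(O[Si](C(C)C)(C(C)C)C(C)C)c(CC=C(C)C)c3O2)c(O[Si](C)(C)C(C)(C)C)cc1O[Si](C)(C)C(C)(C)C
A7 | alternative 3 | (2S)-2-{2,4-bis[(tert-butyldimethylsilyl)oxy]-5-(2-methylbut-3-en-2-yl)phenyl}-6-(2-diazo-5-methylhex-4-enoyl)-2,3-dihydro-4H-pyran-4-one | C=CC(C)(C)c1cc([C@@H]2CC(=O)C=C(C(=O)C(=[N+]=[N-])CC=C(C)C)O2)c(O[Si](C)(C)C(C)(C)C)cc1O[Si](C)(C)C(C)(C)C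
A8 | alternative 3 | (ethynyloxy)triisopropylsilane | C#CO[Si](C(C)C)(C(C)C)C(C)C
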